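## Retrosynthetic overview

1. Pestallic acid J ⇐ one-pot acid deprotection ⇐ Stille coupling of a C2 α-iodoenone with an (R,E)-alkenylstannane (side-chain carbinol from a ketoreductase reduction of hept-6-yn-2-one).
2. Tiglate arm ⇐ Wittig olefination of a lactol from a cis-fused γ-lactone; C3 CH2OH ⇐ Stille hydroxymethylation of the vinyl bromide.
3. cis-Lactone (sets C6) ⇐ intramolecular opening of a C1/C6 α-epoxide by a malonate tethered to the C5 oxygen.
4. C4/C5 cis-diol ⇐ toluene-dioxygenase cis-dihydroxylation of bromobenzene (first stereocentres).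
5. Ring order: the carbocycle is the arene ring (dearomatised, never built); temporary rings follow as dioxolane acetal → epoxide → γ-lactone (opened in the Wittig step) → dioxolane acetal.

Assumption: ring carbons are numbered as in the target (C1 = C=O, C2 = heptenyl-bearing, C3 = CH2OH-bearing, C4/C5 = carbinol carbons, C6 = butenoate-bearing); β is the ring face carrying the C4/C5 oxygens, α the opposite face; PMB = 4-methoxybenzyl, PMP = 4-methoxyphenyl; epimer mixtures at acetal, lactol and malonate α-carbons are carried on because those centres disappear later.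

## Route

Step 1
Reactants: 1 bromobenzene
Product: 2 (1S,2S)-3-bromocyclohexa-3,5-diene-1,2-diol
Conditions: E. coli JM109(pDTG601A) whole cells expressing toluene dioxygenase (a Rieske-type arene cis-dihydroxylating dioxygenase), air, glucose-fed mineral medium, pH 6.8, 35 °C
Reagents that add atoms: dioxygen O=O
Why: Enzymatic enantioselective arene cis-dihydroxylation (catalytic asymmetric dearomatisation) delivers both oxygens to one face of the 2,3-bond, giving the (1S,2S)-diol in >99% ee and fixing C4 and C5 of the target.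

Step 2
Reactants: 2 (1S,2S)-3-bromocyclohexa-3,5-diene-1,2-diol
Product: 3 (3aS,7aS)-4-bromo-2-(4-methoxyphenyl)-3a,7a-dihydro-1,3-benzodioxole (acetal epimers)
Conditions: 4-MeOC6H4CH(OMe)2, CSA (cat.), CH2Cl2, −20 → 0 °C
Reagents that add atoms: 4-methoxybenzaldehyde dimethyl acetal COc1ccc(C(OC)OC)cc1
Why: Acid-catalysed transacetalisation of the cis-diol gives the cis-fused p-methoxybenzylidene acetal without touching C4/C5.

Step 3
Reactants: 3 PMP acetal
Product: 4 (1S,6S)-5-bromo-6-[(4-methoxybenzyl)oxy]cyclohexa-2,4-dien-1-ol (C4β-OPMB; C5β-OH)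
Conditions: DIBAL-H (3 equiv), CH2Cl2, −78 → −20 °C; Rochelle salt
Reagents that add atoms: none
Why: Regioselective reductive acetal opening, expected because aluminium coordinates the less hindered oxygen remote from C–Br, which is released as the free C5–OH while the PMB ether stays on C4.

Step 4
Reactants: 4 mono-PMB dienol; 5 monomethyl malonate
Product: 6 (1S,6S)-5-bromo-6-[(4-methoxybenzyl)oxy]cyclohexa-2,4-dien-1-yl methyl malonate
Conditions: DCC, DMAP (cat.), CH2Cl2, 0 °C
Reagents that add atoms: none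
Why: Steglich esterification puts the carbon nucleophile on the C5 oxygen (β face) with retention at C5.

Step 5
Reactants: 6 dienyl methyl malonate
Product: 7 3-bromo-1α,6α-epoxy-4β-[(4-methoxybenzyl)oxy]cyclohex-2-en-5β-yl methyl malonate
Conditions: mCPBA, CH2Cl2 / aq. phosphate buffer pH 7.5, 0 °C
Reagents that add atoms: mCPBA OOC(=O)c1cccc(Cl)c1
Why: Prilezhaev epoxidation of the electron-richer, non-brominated alkene occurs anti to the two β-oxygen substituents, giving the α-epoxide (new centres C1 and C6).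

Step 6
Reactants: 7 α-epoxy malonate
Product: 8 cis-fused α-(methoxycarbonyl)-γ-lactone alcohol (C5β–O–CO–CH(CO2Me)–C6β; C1α-OH; C3-Br; C4β-OPMB; epimers at the lactone α-carbon)
Conditions: NaH (1.05 equiv), THF/DMF 5:1, 0 → 40 °C; aq. NH4Cl
Reagents that add atoms: none
Why: Intramolecular SN2 epoxide opening (5-exo-tet) by the tethered malonate anion attacks C6 from the β face, anti to the α-epoxide, so the new C6–C bond is cis to the C5 oxygen and C1–OH is left α.

Step 7
Reactants: 8 α-(methoxycarbonyl) lactone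
Product: 9 cis-fused γ-lactone (C5β–O–CO–CH2–C6β; C1α-OH; C3-Br; C4β-OPMB)
Conditions: LiCl, H2O, DMSO, 130 °C
Reagents that add atoms: none
Why: Krapcho dealkoxycarbonylation removes the activating ester; C6 is β to the lactone carbonyl and cannot epimerise.

Step 8
Reactants: 9 bromo lactone; 10 (tributylstannyl)methanol
Product: 11 C3-hydroxymethyl lactone diol (C3-CH2OH; C1α-OH; C4β-OPMB; lactone as in 9)
Conditions: Pd(PPh3)4 (8 mol %), 1,4-dioxane, 100 °C
Reagents that add atoms: none
Why: Stille (Kosugi) hydroxymethylation of the vinyl bromide installs the C3 carbon under neutral conditions.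

Step 9
Reactants: 11 lactone diol
Product: 12 C3-CH2OTBS lactone (C1α-OH free)
Conditions: TBSCl (1.05 equiv), imidazole, CH2Cl2, −20 → 0 °C
Reagents that add atoms: TBSCl CC(C)(C)[Si](C)(C)Cl
Why: Chemoselective silylation of the primary allylic alcohol over the hindered secondary C1–OH.

Step 10
Reactants: 12 silyl ether lactone
Product: 13 lactol (C5β–O–CH(OH)–CH2–C6β; anomers)
Conditions: DIBAL-H (2.5 equiv), CH2Cl2, −78 °C; Rochelle salt
Reagents that add atoms: none
Why: DIBAL half-reduction of the γ-lactone stops at the stable tetrahedral aluminate at −78 °C.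

Step 11
Reactants: 14 tert-butyl (triphenylphosphoranylidene)acetate
Product: 16 tert-butyl 2-(triphenylphosphoranylidene)propanoate, via phosphonium iodide 15 (not isolated)
Conditions: MeI, CH2Cl2, rt; then 2 M aq. NaOH/CH2Cl2, 0 °C
Reagents that add atoms: iodomethane CI
Why: C-alkylation of the stabilised ylide followed by deprotonation of the phosphonium salt gives the achiral α-methyl ylide.

Step 12
Reactants: 13 lactol; 16 tert-butyl 2-(triphenylphosphoranylidene)propanoate
Product: 18 tert-butyl (E)-2-methylbut-2-enoate diol (C6β-CH2CH=C(Me)CO2tBu; C5β-OH; C1α-OH; C4β-OPMB; C3-CH2OTBS), via open-chain hydroxy aldehyde 17 (not isolated)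
Conditions: toluene, 90 °C
Reagents that add atoms: none
Why: Wittig olefination of the lactol through its open aldehyde with an α-methyl stabilised ylide gives the (E)-trisubstituted enoate and frees C5–OH.

Step 13
Reactants: 18 enoate diol
Product: 19 C4/C5 cis-fused PMP acetal with C1α-OH free (acetal epimers)
Conditions: DDQ (1.2 equiv), 4 Å MS, dry CH2Cl2, 0 °C
Reagents that add atoms: none
Why: Oikawa–Yonemitsu oxidative acetalisation, in which DDQ oxidises the PMB ether to an oxocarbenium ion that the cis-vicinal C5–OH traps.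

Step 14
Reactants: 19 allylic alcohol
Product: 20 enone (C1=O; C2-H; C3-CH2OTBS; C4/C5 PMP acetal; C6β side chain)
Conditions: Dess–Martin periodinane, pyridine, CH2Cl2, 0 °C → rt
Reagents that add atoms: none
Why: Dess–Martin oxidation of the only free alcohol gives the enone under buffered, non-enolising conditions, so the β-alkoxy ketone neither eliminates nor epimerises at C6.

Step 15
Reactants: 20 enone
Product: 21 C2-iodo enone
Conditions: I2 (3 equiv), pyridine/CH2Cl2 1:1, DMAP (0.2 equiv), rt, dark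
Reagents that add atoms: iodine II
Why: Johnson α-iodination (nucleophile-catalysed conjugate addition, iodination, elimination) places iodine at C2 using only a weak base.

Step 16
Reactants: 22 hex-5-ynoic acid
Product: 24 N-methoxy-N-methylhex-5-ynamide, via acyl imidazolide 23 (not isolated)
Conditions: CDI, CH2Cl2, rt; then MeNH(OMe)·HCl, rt
Reagents that add atoms: N,O-dimethylhydroxylamine hydrochloride CNOC.Cl
Why: CDI activation and aminolysis give the Weinreb amide.

Step 17
Reactants: 24 N-methoxy-N-methylhex-5-ynamide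
Product: 25 hept-6-yn-2-one
Conditions: MeMgBr (2.3 equiv), THF, 0 °C; aq. NH4Cl
Reagents that add atoms: methylmagnesium bromide C[Mg]Br
Why: Weinreb ketone synthesis, where the first equivalent deprotonates the alkyne and the chelated tetrahedral intermediate prevents over-addition.

Step 18
Reactants: 25 hept-6-yn-2-one
Product: 26 (2R)-hept-6-yn-2-ol
Conditions: (R)-selective NADPH-dependent ketoreductase (alcohol dehydrogenase class, Lactobacillus kefir type), NADP+ (cat.), i-PrOH (10 % v/v), phosphate buffer pH 7, 30 °C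
Reagents that add atoms: none
Why: Enzymatic asymmetric ketone reduction with anti-Prelog hydride delivery to the si face gives the (R)-carbinol in >99% ee, with i-PrOH recycling the cofactor.

Step 19
Reactants: 26 (2R)-hept-6-yn-2-ol
Product: 27 (2R)-hept-6-yn-2-yl acetate
Conditions: Ac2O, pyridine, DMAP (cat.), CH2Cl2, rt
Reagents that add atoms: acetic anhydride CC(=O)OC(C)=O
Why: O-Acylation with retention installs the acetate of the target early, since it survives all later neutral and acidic steps.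

Step 20
Reactants: 27 (2R)-hept-6-yn-2-yl acetate
Product: 28 (2R)-7-bromohept-6-yn-2-yl acetate
Conditions: NBS, AgNO3 (10 mol %), acetone, rt
Reagents that add atoms: N-bromosuccinimide BrN1C(=O)CCC1=O
Why: Silver-catalysed electrophilic bromination of the terminal alkyne.

Step 21
Reactants: 28 (2R)-7-bromohept-6-yn-2-yl acetate
Product: 30 (2R,6E)-7-(tributylstannyl)hept-6-en-2-yl acetate, via bromostannyl alkene 29 (not isolated)
Conditions: Bu3SnH (2.2 equiv), Pd2(dba)3 (1 mol %), PPh3 (8 mol %), THF, rt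
Reagents that add atoms: tributyltin hydride CCCC[SnH](CCCC)CCCC
Why: Pd-catalysed syn-hydrostannation of the 1-bromoalkyne followed by Pd-mediated reduction of the C–Br bond with retention gives the (E)-vinylstannane only.

Step 22
Reactants: 21 C2-iodo enone; 30 (2R,6E)-7-(tributylstannyl)hept-6-en-2-yl acetate
Product: 31 fully protected pestallic acid J (C3-CH2OTBS; C4/C5 PMP acetal; tert-butyl ester)
Conditions: Pd2(dba)3 (5 mol %), AsPh3 (20 mol %), CuI (10 mol %), NMP, rt → 40 °C
Reagents that add atoms: none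
Why: Stille cross-coupling of the α-iodoenone with the alkenylstannane is base-free and retains the alkene geometry and C6.

Step 23
Reactants: 31 protected pestallic acid J
Product: 32 pestallic acid J
Conditions: TFA/CH2Cl2/H2O 4:5:1, 0 °C → rt
Reagents that add atoms: none
Why: One-pot acidolysis (acetal hydrolysis, desilylation, E1 cleavage of the tert-butyl ester) frees the triol acid; the secondary acetate survives and no base is present to epimerise C6 or dehydrate the β-hydroxy ketone.

## Compound list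

1 | bromobenzene | Brc1ccccc1 | starting material
2 | (1S,2S)-3-bromocyclohexa-3,5-diene-1,2-diol | C1=C(Br)[C@@H](O)[C@@H](O)C=C1 | intermediate
3 | (3aS,7aS)-4-bromo-2-(4-methoxyphenyl)-3a,7a-dihydro-1,3-benzodioxole (acetal epimers) | C1=C(Br)[C@H]2OC(c3ccc(OC)cc3)O[C@H]2C=C1 | intermediate
4 | (1S,6S)-5-bromo-6-[(4-methoxybenzyl)oxy]cyclohexa-2,4-dien-1-ol | C1=C(Br)[C@@H](OCc2ccc(OC)cc2)[C@@H](O)C=C1 | intermediate
5 | monomethyl malonate (3-methoxy-3-oxopropanoic acid) | COC(=O)CC(=O)O | starting material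
6 | (1S,6S)-5-bromo-6-[(4-methoxybenzyl)oxy]cyclohexa-2,4-dien-1-yl methyl malonate | C1=C(Br)[C@@H](OCc2ccc(OC)cc2)[C@@H](OC(=O)CC(=O)OC)C=C1 | intermediate
7 | 3-bromo-1α,6α-epoxy-4β-[(4-methoxybenzyl)oxy]cyclohex-2-en-5β-yl methyl malonate | C1=C(Br)[C@@H](OCc3ccc(OC)cc3)[C@@H](OC(=O)CC(=O)OC)[C@H]2[C@@H]1O2 | intermediate
8 | cis-fused α-(methoxycarbonyl)-γ-lactone, C1α-OH, C3-Br, C4β-OPMB (epimers at lactone α-carbon) | C1=C(Br)[C@@H](OCc3ccc(OC)cc3)[C@H]2OC(=O)C(C(=O)OC)[C@H]2[C@@H]1O | intermediate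
9 | cis-fused γ-lactone (C5β–O–CO–CH2–C6β), C1α-OH, C3-Br, C4β-OPMB | C1=C(Br)[C@@H](OCc3ccc(OC)cc3)[C@H]2OC(=O)C[C@H]2[C@@H]1O | intermediate
10 | (tributylstannyl)methanol | CCCC[Sn](CCCC)(CCCC)CO | starting material
11 | C3-hydroxymethyl lactone diol | C1=C(CO)[C@@H](OCc3ccc(OC)cc3)[C@H]2OC(=O)C[C@H]2[C@@H]1O | intermediate
12 | C3-(tert-butyldimethylsilyloxymethyl) lactone, C1α-OH | C1=C(CO[Si](C)(C)C(C)(C)C)[C@@H](OCc3ccc(OC)cc3)[C@H]2OC(=O)C[C@H]2[C@@H]1O | intermediate
13 | lactol of 12 (anomers) | C1=C(CO[Si](C)(C)C(C)(C)C)[C@@H](OCc3ccc(OC)cc3)[C@H]2OC(O)C[C@H]2[C@@H]1O | intermediate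
14 | tert-butyl (triphenylphosphoranylidene)acetate | CC(C)(C)OC(=O)C=P(c1ccccc1)(c1ccccc1)c1ccccc1 | starting material
15 | [1-(tert-butoxy)-1-oxopropan-2-yl]triphenylphosphonium iodide | CC(C(=O)OC(C)(C)C)[P+](c1ccccc1)(c1ccccc1)c1ccccc1.[I-] | intermediate
16 | tert-butyl 2-(triphenylphosphoranylidene)propanoate | CC(C(=O)OC(C)(C)C)=P(c1ccccc1)(c1ccccc1)c1ccccc1 | intermediate
17 | open-chain hydroxy aldehyde (C6β-CH2CHO, C5β-OH, C1α-OH) | C1=C(CO[Si](C)(C)C(C)(C)C)[C@@H](OCc3ccc(OC)cc3)[C@@H](O)[C@@H](CC=O)[C@@H]1O | intermediate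
18 | tert-butyl (E)-2-methylbut-2-enoate diol (C6β side chain, C5β-OH, C1α-OH, C4β-OPMB, C3-CH2OTBS) | C1=C(CO[Si](C)(C)C(C)(C)C)[C@@H](OCc3ccc(OC)cc3)[C@@H](O)[C@@H](C/C=C(\C)C(=O)OC(C)(C)C)[C@@H]1O | intermediate
19 | C4/C5 cis-fused PMP acetal, C1α-OH (acetal epimers) | C1=C(CO[Si](C)(C)C(C)(C)C)[C@H]2OC(c3ccc(OC)cc3)O[C@H]2[C@@H](C/C=C(\C)C(=O)OC(C)(C)C)[C@@H]1O | intermediate
20 | enone (C1=O) with C4/C5 PMP acetal | C1=C(CO[Si](C)(C)C(C)(C)C)[C@H]2OC(c3ccc(OC)cc3)O[C@H]2[C@@H](C/C=C(\C)C(=O)OC(C)(C)C)C1=O | intermediate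
21 | C2-iodo enone | IC1=C(CO[Si](C)(C)C(C)(C)C)[C@H]2OC(c3ccc(OC)cc3)O[C@H]2[C@@H](C/C=C(\C)C(=O)OC(C)(C)C)C1=O | intermediate
22 | hex-5-ynoic acid | C#CCCCC(=O)O | starting material
23 | 1-(hex-5-ynoyl)imidazole | C#CCCCC(=O)n1ccnc1 | intermediate
24 | N-methoxy-N-methylhex-5-ynamide | C#CCCCC(=O)N(C)OC | intermediate
25 | hept-6-yn-2-one | C#CCCCC(C)=O | intermediate
26 | (2R)-hept-6-yn-2-ol | C[C@@H](O)CCCC#C | intermediate
27 | (2R)-hept-6-yn-2-yl acetate | CC(=O)O[C@H](C)CCCC#C | intermediate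
28 | (2R)-7-bromohept-6-yn-2-yl acetate | CC(=O)O[C@H](C)CCCC#CBr | intermediate
29 | (2R,6E)-7-bromo-7-(tributylstannyl)hept-6-en-2-yl acetate | CC(=O)O[C@H](C)CCC/C=C(\Br)[Sn](CCCC)(CCCC)CCCC | intermediate
30 | (2R,6E)-7-(tributylstannyl)hept-6-en-2-yl acetate | CC(=O)O[C@H](C)CCC/C=C/[Sn](CCCC)(CCCC)CCCC | intermediate
31 | protected pestallic acid J (C3-CH2OTBS, C4/C5 PMP acetal, tert-butyl ester) | CC(=O)O[C@H](C)CCC/C=C/C1=C(CO[Si](C)(C)C(C)(C)C)[C@H]2OC(c3ccc(OC)cc3)O[C@H]2[C@@H](C/C=C(\C)C(=O)OC(C)(C)C)C1=O | intermediate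
32 | pestallic acid J: (2E)-4-{(1R,5R,6S)-3-[(1E,6R)-6-acetoxyhept-1-en-1-yl]-5,6-dihydroxy-4-(hydroxymethyl)-2-oxocyclohex-3-en-1-yl}-2-methylbut-2-enoic acid | CC(=O)O[C@H](C)CCC/C=C/C1=C(CO)[C@@H](O)[C@@H](O)[C@@H](C/C=C(\C)C(=O)O)C1=O | target

## Step count and risk

Total steps: 23 (16 on the core line, 6 for the stannane, 1 for the ylide).
Longest linear sequence: 16 steps (1 → 32 through steps 1–10, 12–15, 22, 23).

Most likely to fail:

Step 6 (key C6–C bond). The tethered malonate could attack the allylic C1 instead of C6, or the base could trigger aromatisation. Fallback: set out from 6 and use a cyclic sulfate as the electrophile instead of the epoxide. OsO4 (cat.)/NMO dihydroxylates the distal alkene from the α face to give the 1α,6α-diol F3. SO2Cl2/pyridine at −78 °C closes the cyclic sulfate F4. NaH at 0 °C then triggers the 5-exo displacement at C6 and gives the C1 sulfate monoester sodium salt F5. Catalytic H2SO4 in wet THF cleaves the sulfate ester, and the route is rejoined at 8.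

Step 15 (α-iodination of a β,β-disubstituted, base-sensitive enone). It may be sluggish, or eliminate the C5 oxygen. Fallback: set out from 19 and bring the C2 halogen in through an epoxide instead of an enone iodination. VO(acac)2/t-BuOOH epoxidises C2=C3 syn to the C1 hydroxyl to give the α-epoxy alcohol F6. Dess–Martin oxidation gives the epoxy ketone F7. LiBr/AcOH opens it by SN2 at C2 (α to the carbonyl) to the bromohydrin F8. SOCl2/pyridine dehydrates the tertiary alcohol to the α-bromoenone F9. Stille coupling of F9 with 30 (Pd2(dba)3, AsPh3, toluene, 90 °C) rejoins the route at 31.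

Step 3 (regiochemistry of the DIBAL acetal opening). The free hydroxyl must end up on C5; the selectivity is argued from sterics, not guaranteed. Fallback: set out from 2 and differentiate the diol by protecting groups. Thexyldimethylsilyl chloride/imidazole (DMF, −10 °C) silylates only the less hindered C5 hydroxyl to give the mono-silyl ether F1. PMB trichloroacetimidate with catalytic La(OTf)3 benzylates C4–OH to give the silyl PMB diether F2. TBAF removes the silyl group, and the route is rejoined at 4.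

## Further compounds

F1 | step 3 | (1S,6S)-2-bromo-6-{[(2,3-dimethylbutan-2-yl)dimethylsilyl]oxy}cyclohexa-2,4-dien-1-ol | C1=C(Br)[C@@H](O)[C@@H](O[Si](C)(C)C(C)(C)C(C)C)C=C1
F2 | step 3 | thexyldimethylsilyl ether of 4 (C4β-OPMB, C5β-OSi) | C1=C(Br)[C@@H](OCc2ccc(OC)cc2)[C@@H](O[Si](C)(C)C(C)(C)C(C)C)C=C1
F3 | step 6 | 3-bromo-1α,6α-dihydroxy-4β-[(4-methoxybenzyl)oxy]cyclohex-2-en-5β-yl methyl malonate | C1=C(Br)[C@@H](OCc3ccc(OC)cc3)[C@@H](OC(=O)CC(=O)OC)[C@H](O)[C@@H]1O
F4 | step 6 | C1α,C6α cyclic sulfate of F3 | C1=C(Br)[C@@H](OCc3ccc(OC)cc3)[C@@H](OC(=O)CC(=O)OC)[C@@H]2OS(=O)(=O)O[C@H]12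
F5 | step 6 | sodium C1α-sulfate monoester of 8 | C1=C(Br)[C@@H](OCc3ccc(OC)cc3)[C@H]2OC(=O)C(C(=O)OC)[C@H]2[C@@H]1OS(=O)(=O)[O-].[Na+]
F6 | step 15 | C2,C3-α-epoxy alcohol from 19 (C1α-OH) | O1[C@@H]2[C@@]1(CO[Si](C)(C)C(C)(C)C)[C@H]3OC(c4ccc(OC)cc4)O[C@H]3[C@@H](C/C=C(\C)C(=O)OC(C)(C)C)[C@@H]2O
F7 | step 15 | C2,C3-α-epoxy ketone | O1[C@@H]2[C@@]1(CO[Si](C)(C)C(C)(C)C)[C@H]3OC(c4ccc(OC)cc4)O[C@H]3[C@@H](C/C=C(\C)C(=O)OC(C)(C)C)C2=O
F8 | step 15 | C2β-bromo C3α-hydroxy ketone (bromohydrin) | Br[C@H]1[C@@](O)(CO[Si](C)(C)C(C)(C)C)[C@H]2OC(c3ccc(OC)cc3)O[C@H]2[C@@H](C/C=C(\C)C(=O)OC(C)(C)C)C1=O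
F9 | step 15 | C2-bromo enone (bromo analogue of 21) | BrC1=C(CO[Si](C)(C)C(C)(C)C)[C@H]2OC(c3ccc(OC)cc3)O[C@H]2[C@@H](C/C=C(\C)C(=O)OC(C)(C)C)C1=O
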